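**Assumption:** the target has no stereocentre (it is an achiral, symmetric methylene-bis-acylphloroglucinol), so "single enantiomer" carries no stereochemical demand and no stereocontrol is needed.

## Retrosynthetic overview
1. Cut both Ar–CH2 bonds of the symmetric dimer: target 12 comes from two molecules of pseudoaspidinol 8 plus formaldehyde, joined at the only free ring position of 8.
2. 8 comes from 3-methylphlorobutyrophenone 3 by methylating the hindered 2-OH while the 4-OH and 6-OH are masked as tosylates (3 → 5 → 7 → 8).
3. 3 comes from 2-methylphloroglucinol 1 and butanoyl chloride 2 by Friedel–Crafts C-acylation.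
4. No ring is formed: both benzene rings are carried in from commercial 1.

## Route

Step 1
Reactants: 1 2-methylbenzene-1,3,5-triol (2-methylphloroglucinol); 2 butanoyl chloride
Product: 3 1-(2,4,6-trihydroxy-3-methylphenyl)butan-1-one
Conditions: AlCl3 (4 equiv), PhNO2–CH2Cl2, 0 °C to 45 °C; then ice/1 M HCl
Reagents that add atoms: butanoyl chloride 2, CCCC(=O)Cl
Why: Friedel–Crafts C-acylation of the highly activated phloroglucinol ring, where the two free positions of 1 are equivalent (one regioisomer) and the aluminium-complexed aryl ketone resists a second acylation.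

Step 2
Reactants: 3 1-(2,4,6-trihydroxy-3-methylphenyl)butan-1-one; 4 4-methylbenzenesulfonyl chloride (2.05 equiv)
Product: 5 4-butanoyl-5-hydroxy-6-methyl-1,3-phenylene bis(4-methylbenzenesulfonate)
Conditions: TsCl (2.05 equiv), K2CO3 (3 equiv), acetone, reflux; crystallise
Reagents that add atoms: 4-methylbenzenesulfonyl chloride 4, Cc1ccc(cc1)S(=O)(=O)Cl
Why: Regioselective O-sulfonylation, in which the acidic non-chelated 4-OH and the less hindered ortho 6-OH react while the 2-OH (flanked by methyl and acyl, hydrogen-bonded to C=O) is left free, and the hard sulfonyl electrophile avoids C-substitution.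

Step 3
Reactants: 5 4-butanoyl-5-hydroxy-6-methyl-1,3-phenylene bis(4-methylbenzenesulfonate); 6 iodomethane
Product: 7 4-butanoyl-5-methoxy-6-methyl-1,3-phenylene bis(4-methylbenzenesulfonate)
Conditions: MeI (5 equiv), K2CO3, acetone, reflux, 24 h
Reagents that add atoms: iodomethane 6, CI
Why: Williamson O-methylation of the only remaining phenol, with the aryl tosylates stable to anhydrous carbonate and the tosylated ring too deactivated for C-methylation.

Step 4
Reactants: 7 4-butanoyl-5-methoxy-6-methyl-1,3-phenylene bis(4-methylbenzenesulfonate)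
Product: 8 1-(4,6-dihydroxy-2-methoxy-3-methylphenyl)butan-1-one (pseudoaspidinol)
Conditions: KOH, H2O–MeOH, reflux, N2; then aq HCl
Reagents that add atoms: none
Why: Nucleophilic S–O cleavage (sulfonate hydrolysis) of aryl tosylates activated by the ortho/para ketone, which leaves the methyl ether and the ketone untouched.

Step 5
Reactants: 8 1-(4,6-dihydroxy-2-methoxy-3-methylphenyl)butan-1-one (2 equiv); 9 formaldehyde (0.5 equiv)
Product: 12 pseudoaspidin, via hydroxymethylphenol 10 (not isolated), via ortho-quinone methide 11 (not isolated)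
Conditions: 37% aq HCHO (0.5 equiv), 1% aq KOH, 0 °C to rt, N2; then aq HCl
Reagents that add atoms: formaldehyde 9, C=O
Why: Lederer–Manasse hydroxymethylation at the single free ring position (between the two OH groups), loss of water to the ortho-quinone methide and conjugate addition of a second phenolate give the methylene bridge, and no position is left for oligomerisation.

## Compound list
1 | 2-methylbenzene-1,3,5-triol (2-methylphloroglucinol) | Cc1c(O)cc(O)cc1O | starting material
2 | butanoyl chloride | CCCC(=O)Cl | starting material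
3 | 1-(2,4,6-trihydroxy-3-methylphenyl)butan-1-one | CCCC(=O)c1c(O)cc(O)c(C)c1O | intermediate
4 | 4-methylbenzenesulfonyl chloride | Cc1ccc(cc1)S(=O)(=O)Cl | starting material
5 | 4-butanoyl-5-hydroxy-6-methyl-1,3-phenylene bis(4-methylbenzenesulfonate) | CCCC(=O)c1c(O)c(C)c(OS(=O)(=O)c2ccc(C)cc2)cc1OS(=O)(=O)c1ccc(C)cc1 | intermediate
6 | iodomethane | CI | starting material
7 | 4-butanoyl-5-methoxy-6-methyl-1,3-phenylene bis(4-methylbenzenesulfonate) | CCCC(=O)c1c(OC)c(C)c(OS(=O)(=O)c2ccc(C)cc2)cc1OS(=O)(=O)c1ccc(C)cc1 | intermediate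
8 | 1-(4,6-dihydroxy-2-methoxy-3-methylphenyl)butan-1-one (pseudoaspidinol) | CCCC(=O)c1c(OC)c(C)c(O)cc1O | intermediate
9 | formaldehyde | C=O | starting material
10 | 1-[4,6-dihydroxy-5-(hydroxymethyl)-2-methoxy-3-methylphenyl]butan-1-one | CCCC(=O)c1c(OC)c(C)c(O)c(CO)c1O | intermediate
11 | 4-butanoyl-5-hydroxy-3-methoxy-2-methyl-6-methylidenecyclohexa-2,4-dien-1-one | CCCC(=O)C1=C(O)C(=C)C(=O)C(C)=C1OC | intermediate
12 | pseudoaspidin, bis(3-butanoyl-2,6-dihydroxy-4-methoxy-5-methylphenyl)methane | CCCC(=O)c1c(O)c(Cc2c(O)c(C)c(OC)c(C(=O)CCC)c2O)c(O)c(C)c1OC | target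

## Summary
Total step count: 5. Longest linear sequence: 5 (fully linear; the last step joins two molecules of 8).

Three steps most likely to fail:

**Step 2 (regioselective 4,6-ditosylation).** The risk is a mixture of the 4,6- and 2,4-ditosylates or over-tosylation. The fallback sets out from 1 and comes back at 8, and fixes the regiochemistry with a traceless carboxyl group instead of by sterics. Kolbe–Schmitt carboxylation of 1 (KHCO3, CO2, water, 50 °C) gives 2,4,6-trihydroxy-3-methylbenzoic acid F1. Trimethylsilyldiazomethane in MeOH–toluene esterifies the acid and methylates only the non-chelated 4-OH, giving methyl 2,6-dihydroxy-4-methoxy-3-methylbenzoate F2. TiCl4-mediated ortho-acylation with 2 at the single free position gives methyl 3-butanoyl-2,6-dihydroxy-4-methoxy-5-methylbenzoate F3. Saponification (aq NaOH, heat) gives 3-butanoyl-2,6-dihydroxy-4-methoxy-5-methylbenzoic acid F4, which decarboxylates on acidification and warming to 8.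

**Step 3 (methylation of the hindered, chelated phenol).** The risk is a sluggish reaction, and the tosylates forbid stronger base. The fallback sets out from 3 and comes back at 8, using acetal protection so that an irreversible phenoxide alkylation can be used. MOMCl/iPr2NEt in CH2Cl2 gives 1-[2-hydroxy-4,6-bis(methoxymethoxy)-3-methylphenyl]butan-1-one F5. NaH (1.1 equiv)/MeI in DMF at 0 °C gives 1-[2-methoxy-4,6-bis(methoxymethoxy)-3-methylphenyl]butan-1-one F6. HCl in MeOH at 50 °C removes both acetals to give 8.

**Step 5 (formaldehyde coupling).** The risk is stalling at the hydroxymethyl stage or oxidative degradation of the phenolate in aqueous base. The fallback sets out from 8 and comes back at 12 by a Mannich route without free formaldehyde or aqueous alkali. Eschenmoser's salt in CH2Cl2 converts 8 into 1-{5-[(dimethylamino)methyl]-4,6-dihydroxy-2-methoxy-3-methylphenyl}butan-1-one F7. Heating F7 with a second equivalent of 8 in toluene expels dimethylamine, regenerates quinone methide 11 and gives 12.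

Further compounds
F1 | step 2 | 2,4,6-trihydroxy-3-methylbenzoic acid | Cc1c(O)cc(O)c(C(=O)O)c1O
F2 | step 2 | methyl 2,6-dihydroxy-4-methoxy-3-methylbenzoate | COC(=O)c1c(O)cc(OC)c(C)c1O
F3 | step 2 | methyl 3-butanoyl-2,6-dihydroxy-4-methoxy-5-methylbenzoate | CCCC(=O)c1c(O)c(C(=O)OC)c(O)c(C)c1OC
F4 | step 2 | 3-butanoyl-2,6-dihydroxy-4-methoxy-5-methylbenzoic acid | CCCC(=O)c1c(O)c(C(=O)O)c(O)c(C)c1OC
F5 | step 3 | 1-[2-hydroxy-4,6-bis(methoxymethoxy)-3-methylphenyl]butan-1-one | CCCC(=O)c1c(O)c(C)c(OCOC)cc1OCOC
F6 | step 3 | 1-[2-methoxy-4,6-bis(methoxymethoxy)-3-methylphenyl]butan-1-one | CCCC(=O)c1c(OC)c(C)c(OCOC)cc1OCOC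
F7 | step 5 | 1-{5-[(dimethylamino)methyl]-4,6-dihydroxy-2-methoxy-3-methylphenyl}butan-1-one | CCCC(=O)c1c(OC)c(C)c(O)c(CN(C)C)c1O
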